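**Plan**
- Retrosynthetic cuts, in order:
  - the acetate and the glyceryl ester C–O bond (the ester arises by trapping a ketene with (R)-solketal);
  - the C5–side-chain bond (enol triflate plus alkylzinc);
  - ring A, expanded by one carbon, since C1 with its exocyclic carboxyl C9 is a Wolff-contracted C9 cycloheptanone;
  - finally C4–C4a and C9–C8a.
- Enabling feature: C4a and C8a, the adjacent methyl-bearing quaternary fusion carbons of rings A and B, are the two carbons of a tetrasubstituted ring-B alkene. Its allylic carbon C5 bears oxygen, so a cyclopentane-1,3-dione enol ether hung on that oxygen can add across C4a=C8a.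
- Forward order: ring B is bought. A crossed [2+2] and retro-aldol opening fuse a cycloheptane-1,4-dione onto C4a–C8a. C3 is deoxygenated, diazo transfer and photo-Wolff shrink the seven-membered ring to ring A, the C5 ketone becomes triflate and then the homoprenyl alkene, and the glycerol is finished last.
- Stereochemistry: CBS reduction sets C5, and the tether relays it to C4a and C8a. C2 is fixed by equilibration to the exo methyl in the rigid photoadduct, and C1 by thermodynamic ester epimerisation. The glycerol centre comes from (R)-solketal.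

Key step: step 5

Conventions: target numbering is used throughout. C9 is the carboxyl carbon. In the seven-membered-ring compounds the ring runs C8a–C9–C1–C2–C3–C4–C4a. α is the face of the two angular methyl groups and β the opposite face, so the target is 1α-CO2R, 2β-Me, 4aα-Me, 8aα-Me.
Assumption: 8 and 10 are written as open hydroxy ketones; any five-ring hemiketal tautomer (C5–O onto C9 or C3) is taken to react through the open form.

Step 1
Reactants: 1 2,3-dimethylcyclohex-2-en-1-one
Product: 2 (1R)-2,3-dimethylcyclohex-2-en-1-ol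
Conditions: (S)-Me-CBS (10 mol %), BH3·SMe2, THF, −20 °C; MeOH
Reagents that add atoms: none
Why: Corey–Bakshi–Shibata reduction, in which the fully substituted alkenyl arm acts as the large group so that hydride reaches one carbonyl face only and should give the (R)-carbinol (future C5), while the tetrasubstituted alkene resists hydroboration.

Step 2
Reactants: 3 cyclopentane-1,3-dione
Product: 4 3-chlorocyclopent-2-en-1-one
Conditions: (COCl)2, DMF (cat.), CH2Cl2, 0 °C to rt
Reagents that add atoms: oxalyl chloride, O=C(Cl)C(=O)Cl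
Why: Vinylogous acid chloride formation, the enol of the 1,3-dione reacting with oxalyl chloride as a carboxylic acid would.

Step 3
Reactants: 2 (1R)-2,3-dimethylcyclohex-2-en-1-ol; 4 3-chlorocyclopent-2-en-1-one
Product: 5 3-{[(1R)-2,3-dimethylcyclohex-2-en-1-yl]oxy}cyclopent-2-en-1-one
Conditions: NaH, THF, 0 °C; then 4, 0 °C to rt
Reagents that add atoms: none
Why: Addition–elimination of the sodium alkoxide on the β-chloro enone (vinylogous acyl substitution) builds the enol ether without touching the C5–O bond, so the carbinol configuration is retained and the ionisable allylic alcohol never meets acid.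

Step 4
Reactants: 5 3-{[(1R)-2,3-dimethylcyclohex-2-en-1-yl]oxy}cyclopent-2-en-1-one
Product: 6 (5S)-3-{[(1R)-2,3-dimethylcyclohex-2-en-1-yl]oxy}-5-methylcyclopent-2-en-1-one (5R epimer co-formed and carried along)
Conditions: LDA, THF, −78 °C; MeI, −78 to −20 °C
Reagents that add atoms: iodomethane, CI
Why: Kinetic deprotonation of a vinylogous ester takes place at the α′-CH2 (Stork–Danheiser-type alkylation) and places the future C2 methyl next to the future C3 carbonyl; no control by the remote carbinol is needed because this centre is equilibrated in step 5.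

Step 5
Reactants: 6 (5S)-3-{[(1R)-2,3-dimethylcyclohex-2-en-1-yl]oxy}-5-methylcyclopent-2-en-1-one (with its 5R epimer)
Product: 8 5β-hydroxy-2β,4aα,8aα-trimethyl-cis-bicyclo[5.4.0]undecane-3,9-dione, via cage photoadduct 7 (not isolated)
Conditions: hν (medium-pressure Hg, Pyrex, λ > 290 nm), MeCN–acetone 9:1, ca. 5 mM, Ar, 0 °C; concentrate; NaOMe (0.2 equiv), MeOH, rt; then 1 M aq HCl–THF, 0 °C to rt, short contact
Reagents that add atoms: water, O
Why: The enone triplet closes in the 1,5-mode (rule of five, the only mode the two-atom O–C5 tether allows) to a five-membered-ring 1,4-biradical that collapses to the crossed adduct 7, a 2-oxabicyclo[2.1.1]hexane in which the enone α-carbon (C4) is bonded to C4a and the β-carbon (C9) to C8a. Protonation of the C3 carbonyl then lets the ether oxygen push open the strained C4–C9 bond (retro-aldol opening of a donor–acceptor cyclobutane), and hydration of the oxocarbenium ion releases the C5 hydroxyl and the C9 ketone, so the five-membered ring grows by two carbons into the cycloheptane-1,4-dione fused at C4a–C8a. The closest known reactions are the crossed intramolecular photocycloaddition of 3-(allyloxy)cycloalk-2-enones and the de Mayo ring expansion of cyclopentane-1,3-dione enol derivatives. C4a and C8a are set together because both bonds must form suprafacially on the alkene face that carries the C5 oxygen, which makes the two methyl groups cis and ties their absolute configuration to the CBS carbinol. C2 is set in the cage, where the endo face of the cyclopentanone is blocked by the C8a methyl, so base equilibration moves the methyl to the exo face (cis to the C9–O bond), which maps onto the 2β configuration of the target, whereas equilibration in the flexible dione would offer no such bias. The step needs crossed rather than straight regiochemistry, and cycloaddition rather than thermal Claisen rearrangement, secondary photolysis or acid enolisation towards C2; the short tether secures the first, and low temperature, the Pyrex cut-off, stopping at full conversion and a brief cold acid treatment secure the rest.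

Step 6
Reactants: 8 5β-hydroxy-2β,4aα,8aα-trimethyl-cis-bicyclo[5.4.0]undecane-3,9-dione
Product: 10 5β-hydroxy-2β,4aα,8aα-trimethyl-cis-bicyclo[5.4.0]undecan-9-one, via C3 tosylhydrazone 9 (not isolated)
Conditions: TsNHNH2 (1.05 equiv), MeOH, rt; concentrate; catecholborane (3 equiv), CHCl3, −10 °C to rt; NaOAc·3H2O, reflux
Reagents that add atoms: none
Why: Condensation should occur at C3 only because the C9 carbonyl is flanked by quaternary C8a, and hydride reduction of the tosylhydrazone followed by loss of sulfinate and nitrogen (Caglioti-type deoxygenation in its mild borane form) turns C3 into CH2 without conditions that enolise towards C2, which is no longer epimerisable afterwards.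

Step 7
Reactants: 10 5β-hydroxy-2β,4aα,8aα-trimethyl-cis-bicyclo[5.4.0]undecan-9-one
Product: 11 5β-(tert-butyldimethylsilyloxy)-2β,4aα,8aα-trimethyl-cis-bicyclo[5.4.0]undecan-9-one
Conditions: TBSOTf (1.1 equiv), 2,6-lutidine, CH2Cl2, −78 to 0 °C
Reagents that add atoms: tert-butyldimethylsilyl triflate, CC(C)(C)[Si](C)(C)OS(=O)(=O)C(F)(F)F
Why: Silyl triflate with a hindered pyridine base silylates the neopentyl secondary alcohol faster than it forms enol silanes and masks the hydroxyl for the strong-base step that follows.

Step 8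
Reactants: 11 5β-(tert-butyldimethylsilyloxy)-2β,4aα,8aα-trimethyl-cis-bicyclo[5.4.0]undecan-9-one
Product: 13 1-diazo-5β-(tert-butyldimethylsilyloxy)-2β,4aα,8aα-trimethyl-cis-bicyclo[5.4.0]undecan-9-one, via C1-trifluoroacetyl ketone 12 (not isolated)
Conditions: LiHMDS, THF, −78 °C; CF3CO2CH2CF3; then MsN3, Et3N, H2O (1 equiv), MeCN, rt
Reagents that add atoms: methanesulfonyl azide, CS(=O)(=O)N=[N+]=[N-]
Why: Detrifluoroacetylative (Regitz-type) diazo transfer, in which C9 can enolise only towards C1 because C8a is quaternary and the sulfonyl azide exchanges the activating trifluoroacetyl group for the diazo group.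

Step 9
Reactants: 13 1-diazo-5β-(tert-butyldimethylsilyloxy)-2β,4aα,8aα-trimethyl-cis-bicyclo[5.4.0]undecan-9-one
Product: 14 1-diazo-5β-hydroxy-2β,4aα,8aα-trimethyl-cis-bicyclo[5.4.0]undecan-9-one
Conditions: TBAF, THF, rt to 40 °C
Reagents that add atoms: none
Why: Fluoride desilylation leaves the base-stable disubstituted diazo ketone intact and is done at this stage so that a free C5 hydroxyl never faces a C1 ester, with which the 1β epimer could lactonise.

Step 10
Reactants: 14 1-diazo-5β-hydroxy-2β,4aα,8aα-trimethyl-cis-bicyclo[5.4.0]undecan-9-one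
Product: 15 1-diazo-2β,4aα,8aα-trimethyl-cis-bicyclo[5.4.0]undecane-5,9-dione
Conditions: Dess–Martin periodinane, pyridine, CH2Cl2, 0 °C to rt
Reagents that add atoms: none
Why: Buffered Dess–Martin oxidation converts the hindered secondary alcohol into the C5 ketone under near-neutral conditions that diazo ketones tolerate and retires the C5 stereocentre after it has done its work.

Step 11
Reactants: 15 1-diazo-2β,4aα,8aα-trimethyl-cis-bicyclo[5.4.0]undecane-5,9-dione; 16 (R)-solketal [(4R)-2,2-dimethyl-1,3-dioxolan-4-yl]methanol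
Product: 18 [(4S)-2,2-dimethyl-1,3-dioxolan-4-yl]methyl 2β,4aα,8aα-trimethyl-5-oxo-cis-decalin-1-carboxylate (C1 epimers), via ring-contracted ketene 17 (not isolated)
Conditions: hν (365 nm LED), 16 (5 equiv), THF, rt
Reagents that add atoms: none
Why: Photochemical Wolff rearrangement, in which the s-cis-locked cyclic diazo ketone loses nitrogen with 1,2-shift of C8a from C9 to C1 (retention at the migrating carbon) to contract the seven-membered ring to ring A, and the ketene is captured by the free CH2OH of (R)-solketal, the enantiomer that maps onto the (S)-glyceride, while C1 is formed unselectively and corrected in step 14.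

Step 12
Reactants: 18 [(4S)-2,2-dimethyl-1,3-dioxolan-4-yl]methyl 2β,4aα,8aα-trimethyl-5-oxo-cis-decalin-1-carboxylate (C1 epimers)
Product: 19 C5 enol triflate (C5=C6) of 18 (C1 epimers)
Conditions: KHMDS (1.1 equiv), THF, −78 °C; N-(5-chloro-2-pyridyl)bis(trifluoromethanesulfonimide), −78 to −20 °C
Reagents that add atoms: N-(5-chloro-2-pyridyl)bis(trifluoromethanesulfonimide), Clc1ccc(nc1)N(S(=O)(=O)C(F)(F)F)S(=O)(=O)C(F)(F)F
Why: Kinetic enolate O-triflation, in which the C5 ketone can enolise only towards C6 (C4a is quaternary) and is far more acidic than the hindered ester, so the position of the ring-B double bond is fixed.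

Step 13
Reactants: 19 C5 enol triflate (C1 epimers); 20 5-bromo-2-methylpent-2-ene
Product: 22 [(4S)-2,2-dimethyl-1,3-dioxolan-4-yl]methyl 2β,4aα,8aα-trimethyl-5-(4-methylpent-3-enyl)-1,2,3,4,4a,7,8,8a-octahydronaphthalene-1-carboxylate (C1 epimers), via homoprenylzinc bromide 21 (not isolated)
Conditions: 20, Zn dust, LiCl, THF, 50 °C; then 19, Pd(dppf)Cl2 (5 mol %), THF, 50 °C
Reagents that add atoms: none
Why: Negishi sp2–sp3 coupling, in which the primary alkylzinc halide tolerates ester and acetal groups and the bidentate ligand favours reductive elimination over β-hydride elimination.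

Step 14
Reactants: 22 solketal ester of the full diterpenoid acid (C1 epimers)
Product: 23 [(4S)-2,2-dimethyl-1,3-dioxolan-4-yl]methyl (1S,2R,4aR,8aR)-2,4a,8a-trimethyl-5-(4-methylpent-3-enyl)-1,2,3,4,4a,7,8,8a-octahydronaphthalene-1-carboxylate
Conditions: KOt-Bu (0.3 equiv), (R)-solketal 16 (2 equiv), THF, 50 °C
Reagents that add atoms: none
Why: Thermodynamic epimerisation through the ester enolate with the alkoxide of the ester's own alcohol (degenerate transesterification), in which, with C5 now sp2, only the 1α-ester can be equatorial together with the equatorial 2β-methyl, whereas the 1β epimer meets a syn-axial contact with C5 or C8 in either chair–chair form.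

Step 15
Reactants: 23 (1S,2R,4aR,8aR) solketal ester
Product: 24 (2S)-2,3-dihydroxypropyl (1S,2R,4aR,8aR)-2,4a,8a-trimethyl-5-(4-methylpent-3-enyl)-1,2,3,4,4a,7,8,8a-octahydronaphthalene-1-carboxylate
Conditions: AcOH–H2O 4:1, 40 °C
Reagents that add atoms: none
Why: Mild acid hydrolysis of the isopropylidene acetal, during which the very hindered acyl group should not migrate and the trisubstituted alkenes are inert.

Step 16
Reactants: 24 (2S)-2,3-dihydroxypropyl ester
Product: 26 (2R)-2-acetoxy-3-(tert-butyldimethylsilyloxy)propyl (1S,2R,4aR,8aR)-2,4a,8a-trimethyl-5-(4-methylpent-3-enyl)-1,2,3,4,4a,7,8,8a-octahydronaphthalene-1-carboxylate, via primary silyl ether 25 (not isolated)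
Conditions: TBSCl (1.05 equiv), imidazole, CH2Cl2, 0 °C; then Ac2O, DMAP (cat.), pyridine, 0 °C to rt
Reagents that add atoms: tert-butyldimethylsilyl chloride, CC(C)(C)[Si](C)(C)Cl; acetic anhydride, CC(=O)OC(C)=O
Why: Steric discrimination directs the silyl chloride to the primary hydroxyl and DMAP-catalysed acetylation then caps the secondary hydroxyl in the same flask, so the acetate is placed on glycerol C2 with no free neighbouring hydroxyl.

Step 17
Reactants: 26 2-O-acetyl-3-O-TBS glyceride
Product: 27 CNP0320437.1, (2S)-2-acetoxy-3-hydroxypropyl (1S,2R,4aR,8aR)-2,4a,8a-trimethyl-5-(4-methylpent-3-enyl)-1,2,3,4,4a,7,8,8a-octahydronaphthalene-1-carboxylate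
Conditions: HF·pyridine, pyridine, THF, 0 °C; cold neutral work-up
Reagents that add atoms: none
Why: Buffered HF·pyridine cleaves the primary silyl ether under cold, weakly acidic conditions, the regime in which 1,2-diacylglycerols are least prone to acyl migration.

**Compound list**
1 | 2,3-dimethylcyclohex-2-en-1-one | CC1=C(C)C(=O)CCC1 | starting material
2 | (1R)-2,3-dimethylcyclohex-2-en-1-ol | O[C@@H]1CCCC(C)=C1C | intermediate
3 | cyclopentane-1,3-dione | O=C1CCC(=O)C1 | starting material
4 | 3-chlorocyclopent-2-en-1-one | O=C1CCC(Cl)=C1 | intermediate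
5 | 3-{[(1R)-2,3-dimethylcyclohex-2-en-1-yl]oxy}cyclopent-2-en-1-one | O=C1CCC(O[C@@H]2CCCC(C)=C2C)=C1 | intermediate
6 | (5S)-3-{[(1R)-2,3-dimethylcyclohex-2-en-1-yl]oxy}-5-methylcyclopent-2-en-1-one (drawn epimer; the 5R epimer is co-formed and converges in step 5) | C[C@H]1CC(O[C@@H]2CCCC(C)=C2C)=CC1=O | intermediate
7 | cage photoadduct: cyclobutane C4–C9–C8a–C4a bridged C9–O–C5–C4a (2-oxabicyclo[2.1.1]hexane), cyclopentanone C9–C1–C2–C3–C4 cis-fused, 2-Me exo after equilibration | C[C@H]1C[C@]23O[C@@H]4CCC[C@@]2(C)[C@]4(C)[C@@H]3C1=O | intermediate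
8 | 5β-hydroxy-2β,4aα,8aα-trimethyl-cis-bicyclo[5.4.0]undecane-3,9-dione | O=C1C[C@H](C)C(=O)C[C@]2(C)[C@H](O)CCC[C@]12C | intermediate
9 | C3 tosylhydrazone of 8 | O=C1C[C@H](C)C(=NNS(=O)(=O)c3ccc(C)cc3)C[C@]2(C)[C@H](O)CCC[C@]12C | intermediate
10 | 5β-hydroxy-2β,4aα,8aα-trimethyl-cis-bicyclo[5.4.0]undecan-9-one | O=C1C[C@H](C)CC[C@]2(C)[C@H](O)CCC[C@]12C | intermediate
11 | 5β-TBS ether of 10 | O=C1C[C@H](C)CC[C@]2(C)[C@H](O[Si](C)(C)C(C)(C)C)CCC[C@]12C | intermediate
12 | C1-trifluoroacetyl derivative of 11 | O=C1C(C(=O)C(F)(F)F)[C@H](C)CC[C@]2(C)[C@H](O[Si](C)(C)C(C)(C)C)CCC[C@]12C | intermediate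
13 | 1-diazo-9-ketone, 5β-OTBS | O=C1C(=[N+]=[N-])[C@H](C)CC[C@]2(C)[C@H](O[Si](C)(C)C(C)(C)C)CCC[C@]12C | intermediate
14 | 1-diazo-9-ketone, 5β-OH | O=C1C(=[N+]=[N-])[C@H](C)CC[C@]2(C)[C@H](O)CCC[C@]12C | intermediate
15 | 1-diazo-5,9-dione | O=C1C(=[N+]=[N-])[C@H](C)CC[C@]2(C)C(=O)CCC[C@]12C | intermediate
16 | (R)-solketal, [(4R)-2,2-dimethyl-1,3-dioxolan-4-yl]methanol | CC1(C)OC[C@@H](CO)O1 | starting material
17 | ring-contracted ketene (C1=C9=O on the cis-decalin-5-one) | O=C=C1[C@H](C)CC[C@]2(C)C(=O)CCC[C@]12C | intermediate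
18 | solketal ester of the 5-oxo-cis-decalin-1-carboxylic acid (C1 epimers) | CC1(C)OC[C@@H](COC(=O)C2[C@H](C)CC[C@]3(C)C(=O)CCC[C@]23C)O1 | intermediate
19 | C5 enol triflate (C5=C6; C1 epimers) | CC1(C)OC[C@@H](COC(=O)C2[C@H](C)CC[C@]3(C)C(OS(=O)(=O)C(F)(F)F)=CCC[C@]23C)O1 | intermediate
20 | 5-bromo-2-methylpent-2-ene | CC(C)=CCCBr | starting material
21 | 4-methylpent-3-enylzinc bromide | CC(C)=CCC[Zn]Br | intermediate
22 | solketal ester with C5 homoprenyl group (C1 epimers) | CC1(C)OC[C@@H](COC(=O)C2[C@H](C)CC[C@]3(C)C(CCC=C(C)C)=CCC[C@]23C)O1 | intermediate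
23 | (1S,2R,4aR,8aR) solketal ester (1α-ester) | CC1(C)OC[C@@H](COC(=O)[C@H]2[C@H](C)CC[C@]3(C)C(CCC=C(C)C)=CCC[C@]23C)O1 | intermediate
24 | (2S)-2,3-dihydroxypropyl ester | OC[C@H](O)COC(=O)[C@H]1[C@H](C)CC[C@]2(C)C(CCC=C(C)C)=CCC[C@]12C | intermediate
25 | 3-O-TBS-2-hydroxy glyceride | CC(C)(C)[Si](C)(C)OC[C@H](O)COC(=O)[C@H]1[C@H](C)CC[C@]2(C)C(CCC=C(C)C)=CCC[C@]12C | intermediate
26 | 2-O-acetyl-3-O-TBS glyceride | CC(=O)O[C@@H](CO[Si](C)(C)C(C)(C)C)COC(=O)[C@H]1[C@H](C)CC[C@]2(C)C(CCC=C(C)C)=CCC[C@]12C | intermediate
27 | CNP0320437.1 | CC(=O)O[C@@H](CO)COC(=O)[C@H]1[C@H](C)CC[C@]2(C)C(CCC=C(C)C)=CCC[C@]12C | target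

**Step count**
- Total step count: 17.
- Longest linear sequence: 16 (steps 1 and 3–17, from 1).

**Steps most likely to fail**

Step 5.
- Risk: after the first C–C bond, the triplet 1,4-biradical may fall back to 6 or disproportionate instead of closing. Closure to the bicyclo[2.1.1] cage presses the C8a methyl against the C3 carbonyl carbon. Over-irradiation may also cleave the cage ketone (Norrish type I).
- Fallback idea: the tether is moved from the enol oxygen to the enone α-carbon. The same two bonds then form on the same alkene face in a straight [2+2] that gives a nearly flat, far less crowded cyclobutane. The fallback sets out from 2 and returns at 8.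
- Commercial 3-methoxycyclopent-2-enone is methylated (LDA, MeI) to 3-methoxy-5-methylcyclopent-2-en-1-one F1. This is iodinated with NIS to 2-iodo-3-methoxy-5-methylcyclopent-2-en-1-one F2.
- F2 is carbonylatively esterified with 2 (CO, Pd catalyst, Et3N) to (1R)-2,3-dimethylcyclohex-2-en-1-yl 2-methoxy-4-methyl-5-oxocyclopent-1-ene-1-carboxylate F3.
- Irradiation should give the straight lactone photoadduct F4.
- LiOH opens the lactone and equilibrates the C2 methyl to the exo face of the still rigid tricycle. Cold acidification then triggers methoxy-assisted retro-aldol opening and decarboxylation of the β-keto acid, which gives 8.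

Step 6.
- Risk: site selectivity between the C3 and C9 carbonyls may erode during hydrazone formation. C3 may be masked as a hemiketal by the C5 hydroxyl, or hydrazone–enehydrazine tautomerisation may scramble C2.
- Fallback idea: a radical deoxygenation replaces the hydrazone chemistry. It sets out from 8 and returns at 11, so step 7 is absorbed.
- TBSOTf/2,6-lutidine gives the 5β-silyloxy-3,9-dione F5.
- L-Selectride at −78 °C reduces the less hindered C3 carbonyl without enolisation, giving the C3 carbinol F6.
- Thiocarbonyldiimidazole/DMAP gives the C3 O-(imidazol-1-ylthiocarbonyl) derivative F7.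
- Bu3SnH/AIBN in toluene at 80 °C (Barton–McCombie) delivers 11.

Step 17.
- Risk: the acetyl group may migrate from O2 to the freed O3 (1,2- to 1,3-diacylglycerol isomerisation) during desilylation or chromatography.
- Fallback idea: silicon and fluoride are avoided altogether. The fallback sets out from 24 and returns at 27.
- Trimethyl orthoacetate with catalytic PPTS converts the diol into the cyclic 2-methoxy-2-methyl-1,3-dioxolane orthoacetate F8.
- Brief treatment with cold aqueous acetic acid opens F8 kinetically to the secondary acetate with the primary hydroxyl free, which is 27.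

Further compounds
F1 | step 5 | 3-methoxy-5-methylcyclopent-2-en-1-one | COC1=CC(=O)C(C)C1
F2 | step 5 | 2-iodo-3-methoxy-5-methylcyclopent-2-en-1-one | COC1=C(I)C(=O)C(C)C1
F3 | step 5 | (1R)-2,3-dimethylcyclohex-2-en-1-yl 2-methoxy-4-methyl-5-oxocyclopent-1-ene-1-carboxylate | COC1=C(C(=O)O[C@@H]2CCCC(C)=C2C)C(=O)C(C)C1
F4 | step 5 | straight lactone photoadduct (cyclobutane C4–C9–C8a–C4a, γ-lactone C4–C(=O)–O–C5, 9-OMe, 2-Me exo) | C[C@H]1C[C@]2(OC)[C@@]3(C)CCC[C@H]4OC(=O)[C@]2(C1=O)[C@@]34C
F5 | step 6 | 5β-(tert-butyldimethylsilyloxy)-2β,4aα,8aα-trimethyl-cis-bicyclo[5.4.0]undecane-3,9-dione | O=C1C[C@H](C)C(=O)C[C@]2(C)[C@H](O[Si](C)(C)C(C)(C)C)CCC[C@]12C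
F6 | step 6 | C3 carbinol of F5 (either C3 epimer) | O=C1C[C@H](C)C(O)C[C@]2(C)[C@H](O[Si](C)(C)C(C)(C)C)CCC[C@]12C
F7 | step 6 | C3 O-(imidazol-1-ylthiocarbonyl) derivative of F6 | O=C1C[C@H](C)C(OC(=S)n3ccnc3)C[C@]2(C)[C@H](O[Si](C)(C)C(C)(C)C)CCC[C@]12C
F8 | step 17 | cyclic orthoacetate of 24 (2-methoxy-2-methyl-1,3-dioxolane) | COC1(C)OC[C@@H](COC(=O)[C@H]2[C@H](C)CC[C@]3(C)C(CCC=C(C)C)=CCC[C@]23C)O1
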